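| flask | starting material | reagent | protic impurity | remark | time |
|---|---|---|---|---|---|
| ash | 2.6 mM | 6.6 mM | 5.5 mM | run made earlier |  |
| birch | 26 mM | 6.6 mM | 5.5 mM | run made earlier |  |
| noon | 3.0 mM | 6.60 mM | 5.50 mM |  | 6.0 min |
| summer | 6.0 mM | 6.60 mM | 5.50 mM |  | 6.0 min |
| dawn | 12 mM | 6.60 mM | 5.50 mM |  | 6.0 min |
| winter | 20 mM | 6.60 mM | 5.50 mM |  | 6.0 min |
| midnight | 40 mM | 6.60 mM | 5.50 mM |  | 6.0 min |

| run | time / min | target / % |
|---|---|---|
| ash | 0.500 | 1.4 |
| ash | 0.833 | 3.6 |
| ash | 1.50 | 7.4 |
| ash | 3.00 | 16.2 |
| ash | 6.00 | 29.0 |
| birch | 0.500 | 0.3 |
| birch | 1.50 | 0.5 |
| birch | 3.00 | 0.9 |
| birch | 4.00 | 1.0 |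
| birch | 6.00 | 1.6 |

(scatter of a reading: 0.3 percentage points)

* [target] at the end for noon, summer, dawn, winter, midnight, in this order
* the course of these numbers from the first flask to the last (falls, then rises / falls all the way / hardly changes / rises all the way / rises, then falls)

- "hardly changes" means that all values lie within two and a half points (for a concentration: within two and a half percent of the largest)

I read every flask at 6.0 min, the time of the last ash reading, so the ratio of two flasks' mean rates of target formation was the ratio of their amounts, and time dropped out. Ash had formed 0.754 mM of target and birch 0.416 mM, so the percent yield fell from 29.0% to 1.6% on ten times the charge. From these two charges I assumed that, with reagent and protic impurity charged as in ash, the percent yield at this time does not rise with the charge of starting material. I called ash's value, 29.0%, the yield ceiling: the percent of its charge that a flask charged above ash should not exceed as target at this time.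

For noon this gave a bound from above of 0.870 mM. The bound from below came from ash itself: target formed in the second 3.00 min over that formed in the first was 0.790. As read, the mean rate of target formation sank while starting material was used, although reagent may have fallen too. I therefore took the rate to rise with [starting material] at ash's charge, and expected noon to form at least ash's 0.754 mM.

To tighten this, I counted target as the sole sink of starting material. Mean [starting material] in ash's second interval was then 0.842 of that in the first. The rate ratio lay below this, which points to a first-order response or steeper, though this is a thin reading at a scatter of 0.3 percentage points. So I placed noon between the midpoint, 0.812 mM, and the ceiling. Birch's amount lay below ash's, so I expected the row to rise and then fall.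

The forecast gave 0.8 mM, 1 mM, 0.77 mM, 0.53 mM and 0.27 mM, a course that rises, then falls, holding that “excess starting material inhibits”, and its noon value lay between ash's amount and the ceiling  but below my midpoint.

The flasks gave 0.840 mM, 1.12 mM, 0.879 mM, 0.512 mM and 0.226 mM, a course that rises, then falls.

    starting material + reagent ⇌ intermediate B (K = 1800 /M, k = 2.40 /M/s)
    starting material + reagent ⇌ intermediate A (K = 80.0 /M, k = 1.20 /M/s)
    reagent + intermediate B ⇌ target (K = 3800 /M, k = 0.540 /M/s)
    starting material + protic impurity → quenched substrate (k = 1.40 /M/s)

Noon stood between my midpoint and the ceiling , at 96.6% of it, whereas summer's 1.12 mM was 64.4% of its ceiling of 1.74 mM. In noon at 0.477 min, intermediate B was being made 7.54 times faster than it was used up, each step taken net, and at 6.00 min intermediate B stood at 27.0% of the starting material charged, beside target at 28.0%.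

The earlier runs and the new flask were computed for substances that don't exist.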